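## Retrosynthetic overview

1. The last bond is C6–C7 of the nine-membered ether ring (O, C2–C9; also the ten-membered carbocycle C1–C10). The strategy rests on C7 being a 1,1-disubstituted alkene carbon (exocyclic CH2) between the C6 and C8 methylenes, so it can arrive as a 2-bromoallyl group on C9 and meet a borane grown from the allyl group on C3 (one-pot hydroboration, B-alkyl Suzuki coupling).
2. The bromo diene 31 comes from closing the oxepane (C3–O–C17) by triflate etherification. C3 is set by chelate-controlled allylation of a C3 methyl ketone, and the C11/C12 cis-diol by OsO4 on the convex face, followed by C12 octanoylation.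
3. The tetrahydrofuran (C1, C2, O, C9, C10) comes from a cis-fused γ-lactone, reduced to the lactol acetate and C-glycosylated at C9 with (2-bromoallyl)trimethylsilane. C15 is set by hydroboration of the isopropenyl group.
4. C10–C9 comes from a Still–Wittig [2,3] shift from a C12 oxygen, placed by Wharton transposition of (R)-carvone oxide. C1–C2 comes from an anti aldol of the carvone oxide enolate with a ketal-masked pyruvaldehyde.
5. Ring order: cyclohexane (carvone), tetrahydrofuran (step 10), oxepane (step 19), nine-membered ether (step 20).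

Key step: step 20

Remark: eunicellane numbering is used throughout (C1–C14 ring carbons; C15 the methine on C14, C16 its methyl, C17 its OCH2; C18 the methyl on C3; C19 the CH2 on C7; C20 the methyl on C11). The target is (1S,2S,3S,9S,10R,11R,12S,14S,15R). Tributyl(iodomethyl)stannane and (2-bromoallyl)trimethylsilane are taken as purchasable.

## Route

Step 1
Reactants: 1 (R)-carvone
Product: 2 (1R,4R,6R)-carvone oxide (oxirane across C11–C12, trans to the isopropenyl group)
Conditions: 30% H2O2, NaOH (0.2 equiv), MeOH, 0 °C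
Reagents that add atoms: hydrogen peroxide, OO
Why: Weitz–Scheffer nucleophilic epoxidation of the enone; hydroperoxide adds to C12 axially, anti to the C14 isopropenyl group, so the oxirane (and the C12–O bond used later for chirality transfer) lies trans to it.

Step 2
Reactants: 3 ethyl pyruvate
Product: 4 ethyl 2-methyl-1,3-dioxolane-2-carboxylate
Conditions: ethylene glycol, p-TsOH (cat.), toluene, reflux, Dean–Stark
Reagents that add atoms: ethylene glycol, OCCO
Why: Acid-catalysed ketalisation with azeotropic removal of water masks the future C3 keto group as a dioxolane that withstands the bases, hydrides and Lewis acids ahead.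

Step 3
Reactants: 4 ethyl 2-methyl-1,3-dioxolane-2-carboxylate
Product: 5 2-methyl-1,3-dioxolane-2-carbaldehyde
Conditions: DIBAL-H (1.05 equiv), CH2Cl2, −78 °C; Rochelle salt work-up
Reagents that add atoms: none
Why: Partial ester reduction with DIBAL-H; the α,α-dialkoxy group stabilises the tetrahedral aluminate at −78 °C, which releases the non-enolisable aldehyde only on work-up.

Step 4
Reactants: 2 carvone oxide; 5 2-methyl-1,3-dioxolane-2-carbaldehyde
Product: 7 epoxy ketol (carvone oxide carrying at C1 the (S)-CH(OH)(2-methyl-1,3-dioxolan-2-yl) group, trans to the isopropenyl group; anti aldol), via lithium enolate 6 (not isolated)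
Conditions: LDA, THF, −78 °C; then 5, −78 °C; AcOH quench
Reagents that add atoms: none
Why: Kinetic α′-deprotonation (C11 is quaternary, so only C1 can enolise) gives the ring (E)-enolate, which adds to the aldehyde through a Zimmerman–Traxler chair on the face anti to the C14 isopropenyl group, setting C1 (trans to C14) and C2 (anti aldol) as the target requires.

Step 5
Reactants: 7 epoxy ketol
Product: 8 C2 triethylsilyl ether of 7
Conditions: TESOTf, 2,6-lutidine, CH2Cl2, −78 °C
Reagents that add atoms: triethylsilyl trifluoromethanesulfonate, CC[Si](CC)(CC)OS(=O)(=O)C(F)(F)F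
Why: Silylation of the hindered secondary carbinol with a silyl triflate and a weak base blocks retro-aldol and leaves C12–OH as the only hydroxyl to be alkylated in step 7.

Step 6
Reactants: 8 silylated epoxy ketone
Product: 10 allylic alcohol (C12–OH trans to the C14 isopropenyl group, C10=C11 alkene, C2–OTES), via epoxy hydrazone 9 (not isolated)
Conditions: N2H4·H2O, AcOH, MeOH, 0 → 23 °C
Reagents that add atoms: none
Why: Wharton transposition; the hydrazone opens the oxirane at C11 and loses N2 to give the C10=C11 alkene and the C12 alcohol, whose untouched C–O bond keeps the pseudoaxial configuration set in step 1.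

Step 7
Reactants: 10 allylic alcohol; 11 tributyl(iodomethyl)stannane
Product: 12 C12 (tributylstannyl)methyl ether
Conditions: KH, 18-crown-6 (cat.), THF, 0 °C; then 11, 0 → 23 °C
Reagents that add atoms: none
Why: Williamson etherification of the potassium alkoxide with the reactive α-stannyl iodide; C12–OH is the only free hydroxyl.

Step 8
Reactants: 12 stannylmethyl ether
Product: 14 primary alcohol (C10–CH2OH, i.e. C9, cis to the C1 side chain; C11=C12 alkene; C2–OTES), via alkoxymethyllithium 13 (not isolated)
Conditions: n-BuLi, THF, −78 → −40 °C; H2O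
Reagents that add atoms: none
Why: Still–Wittig [2,3]-sigmatropic rearrangement; tin–lithium exchange gives the α-alkoxymethyllithium, which migrates suprafacially from the pseudoaxial C12 oxygen to C10 on the same face, setting C10 with C9 cis to the C1 side chain and restoring the C11=C12 alkene.

Step 9
Reactants: 14 silyl ether alcohol
Product: 15 1,4-diol (C2–OH, C9–OH)
Conditions: TBAF, THF, 0 °C
Reagents that add atoms: none
Why: Fluoride cleavage of the only silyl ether frees C2–OH.

Step 10
Reactants: 15 1,4-diol
Product: 16 cis-fused γ-lactone (C9 carbonyl, ring O from C2; C3 dioxolane, C11=C12 alkene, C14 isopropenyl)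
Conditions: TEMPO (cat.), PhI(OAc)2, CH2Cl2, 23 °C
Reagents that add atoms: none
Why: TEMPO/PhI(OAc)2 oxidative lactonisation; the primary C9 alcohol is oxidised selectively, the aldehyde is trapped by C2–OH as the five-membered lactol and oxidised on, which closes the future tetrahydrofuran ring (C1, C2, O, C9, C10).

Step 11
Reactants: 16 lactone
Product: 18 primary alcohol (C17–OH, 15R), via C17 alkylborane 17 (not isolated)
Conditions: 9-BBN, THF, 0 → 23 °C; then NaBO3·4H2O, THF–H2O, 23 °C
Reagents that add atoms: sodium perborate, [Na+].[Na+].O[B-]1(O)OO[B-](O)(O)OO1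
Why: Hydroboration–oxidation; 9-BBN adds only to the 1,1-disubstituted C15=C17 alkene (the trisubstituted alkene and the lactone react far more slowly) and, in the rotamer with C14–H eclipsing the C=CH2 bond, from the face turned away from the branched C1 (acyclic 1,2-induction), which should set C15 as 15R.

Step 12
Reactants: 18 primary alcohol
Product: 19 C17 tert-butyldimethylsilyl ether
Conditions: TBSCl, imidazole, DMF, 23 °C
Reagents that add atoms: tert-butyldimethylsilyl chloride, CC(C)(C)[Si](C)(C)Cl
Why: Standard silylation of the primary hydroxyl keeps C17–OH out of the lactol and acylation chemistry.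

Step 13
Reactants: 19 silylated lactone
Product: 21 lactol acetate (C9 anomers), via aluminium hemiacetal 20 (not isolated)
Conditions: DIBAL-H, CH2Cl2, −78 °C; then pyridine, DMAP, Ac2O, −78 → 0 °C
Reagents that add atoms: acetic anhydride, CC(=O)OC(C)=O
Why: One-pot reductive acetylation; DIBAL-H stops at the aluminium hemiacetal at −78 °C, which is acetylated in situ without opening to the hydroxy aldehyde.

Step 14
Reactants: 21 lactol acetate; 22 (2-bromoallyl)trimethylsilane
Product: 23 2,9-cis tetrahydrofuran with the 2-bromoallyl group on C9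
Conditions: BF3·OEt2, CH2Cl2, −78 → −40 °C
Reagents that add atoms: none
Why: Hosomi–Sakurai C-glycosylation; BF3 ionises the anomeric acetate to the bicyclic oxocarbenium ion and the allylsilane adds to C9 on the convex face, anti to the C10–C11 bond, setting C9, while the dioxolane, deactivated by the adjacent C2 oxygen, should stay intact at low temperature.

Step 15
Reactants: 23 bromoallyl tetrahydrofuran
Product: 24 11,12-cis-diol
Conditions: OsO4 (5 mol%), NMO, acetone–H2O, 23 °C
Reagents that add atoms: N-methylmorpholine N-oxide, C[N+]1([O-])CCOCC1; water, O; osmium tetroxide (catalytic oxygen carrier), O=[Os](=O)(=O)=O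
Why: Upjohn dihydroxylation; OsO4 adds syn to the electron-rich trisubstituted C11=C12 alkene on the convex face of the cis-fused bicycle (anti to C9 on C10), setting C11 and C12, while the electron-poor bromoalkene is left alone.

Step 16
Reactants: 24 diol; 25 octanoyl chloride
Product: 26 C12 octanoate (C11–OH free)
Conditions: pyridine, DMAP (cat.), CH2Cl2, 0 °C
Reagents that add atoms: none
Why: DMAP-catalysed acylation of the secondary C12 hydroxyl; the tertiary C11 hydroxyl is too hindered to react.

Step 17
Reactants: 26 octanoate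
Product: 27 keto diol (C3 methyl ketone, C17–OH, C11–OH)
Conditions: 2 M HCl, THF, 40 °C
Reagents that add atoms: water, O
Why: Aqueous acid hydrolyses the dioxolane to the C3 methyl ketone and cleaves the primary TBS ether in the same operation; ester, bromoalkene and tertiary alcohol should tolerate it.

Step 18
Reactants: 27 keto diol; 28 allyltrimethylsilane
Product: 29 tertiary homoallylic alcohol (3S; allyl and methyl on C3, C17–OH and C11–OH free)
Conditions: TiCl4 (3 equiv), CH2Cl2, −78 °C; then 28, −78 °C
Reagents that add atoms: none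
Why: Chelate-controlled Hosomi–Sakurai allylation; TiCl4 bridges the C3 carbonyl and the tetrahydrofuran oxygen and the allylsilane attacks the ketone on the side of H2, away from C1 (Cram chelate model), setting C3 as 3S.

Step 19
Reactants: 29 tertiary homoallylic alcohol
Product: 31 tricyclic bromo diene (oxepane C3–O–C17 closed; allyl on C3, 2-bromoallyl on C9, C12 octanoate, C11–OH), via C17 triflate 30 (not isolated)
Conditions: Tf2O (1.2 equiv), 2,6-lutidine, CH2Cl2, −78 → 0 °C
Reagents that add atoms: none
Why: The primary C17 hydroxyl is triflated selectively at −78 °C and the tertiary C3 hydroxyl displaces the triflate (7-exo-tet etherification), closing the oxepane (C3, O, C17, C15, C14, C1, C2); the C11 tertiary alcohol cannot reach C17.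

Step 20
Reactants: 31 tricyclic bromo diene
Product: 33 CNP0286133.1 (target), via C6 alkylborane 32 (not isolated)
Conditions: 9-BBN, THF, 23 °C; then degassed aq. Cs2CO3; slow addition to Pd(dppf)Cl2 (20 mol%), AsPh3, DMF–THF–H2O, 50 °C, 2 mM
Reagents that add atoms: none
Why: 9-BBN adds anti-Markovnikov to the monosubstituted C5=C6 alkene of the C3 allyl group (boron on C6); after aqueous base has destroyed excess B–H, Pd(0) inserts into the C7–Br bond, the base-activated alkylborate transfers C6 to palladium with retention, and reductive elimination forms C6–C7. The closest known reaction type is the one-pot hydroboration/intramolecular B-alkyl Suzuki–Miyaura macrocyclisation, applied here to a nine-membered ring. The nine-membered ether ring (O, C2–C9; also the ten-membered carbocycle C1–C10) closes in the exo mode, the C7=C19 methylene staying outside the ring. No stereocentre is formed, since C6 and C7 are not stereogenic and all nine centres are already in place. The step needs hydroboration of the allyl group only and ring closure over oligomerisation: the bromoalkene is electron-poor and 1,1-disubstituted and so reacts slowly with 9-BBN, and the 2,9-cis tetrahydrofuran and the oxepane hold the C3 and C9 arms on one face, which slow addition at high dilution should exploit. The octanoate and the free C11 tertiary alcohol should tolerate aqueous Cs2CO3 at 50 °C, and any B–O bond formed at C11 is cleaved by the base.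

## Compound list

1 | (R)-carvone | CC1=CC[C@H](CC1=O)C(C)=C | starting material
2 | (1R,4R,6R)-carvone oxide | C=C(C)[C@@H]1C[C@H]2O[C@@]2(C)C(=O)C1 | intermediate
3 | ethyl pyruvate | CCOC(=O)C(C)=O | starting material
4 | ethyl 2-methyl-1,3-dioxolane-2-carboxylate | CCOC(=O)C1(C)OCCO1 | intermediate
5 | 2-methyl-1,3-dioxolane-2-carbaldehyde | O=CC1(C)OCCO1 | intermediate
6 | lithium enolate of 2 (C10–OLi, C1=C10) | C=C(C)[C@@H]1C[C@H]2O[C@@]2(C)C(O[Li])=C1 | intermediate
7 | epoxy ketol (anti aldol at C1/C2, trans to isopropenyl) | C=C(C)[C@@H]1C[C@H]2O[C@@]2(C)C(=O)[C@H]1[C@H](O)C3(C)OCCO3 | intermediate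
8 | C2 triethylsilyl ether of 7 | C=C(C)[C@@H]1C[C@H]2O[C@@]2(C)C(=O)[C@H]1[C@H](O[Si](CC)(CC)CC)C3(C)OCCO3 | intermediate
9 | epoxy hydrazone of 8 | C=C(C)[C@@H]1C[C@H]2O[C@@]2(C)C(=NN)[C@H]1[C@H](O[Si](CC)(CC)CC)C3(C)OCCO3 | intermediate
10 | C12 allylic alcohol, C10=C11 alkene, C2–OTES | C=C(C)[C@@H]1C[C@@H](O)C(C)=C[C@H]1[C@H](O[Si](CC)(CC)CC)C2(C)OCCO2 | intermediate
11 | tributyl(iodomethyl)stannane | CCCC[Sn](CCCC)(CCCC)CI | starting material
12 | C12 (tributylstannyl)methyl ether | C=C(C)[C@@H]1C[C@@H](OC[Sn](CCCC)(CCCC)CCCC)C(C)=C[C@H]1[C@H](O[Si](CC)(CC)CC)C2(C)OCCO2 | intermediate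
13 | C12 (lithiomethyl) ether | C=C(C)[C@@H]1C[C@@H](OC[Li])C(C)=C[C@H]1[C@H](O[Si](CC)(CC)CC)C2(C)OCCO2 | intermediate
14 | C9 primary alcohol, C11=C12 alkene, C2–OTES | C=C(C)[C@@H]1CC=C(C)[C@@H](CO)[C@H]1[C@H](O[Si](CC)(CC)CC)C2(C)OCCO2 | intermediate
15 | C2,C9 1,4-diol | C=C(C)[C@@H]1CC=C(C)[C@@H](CO)[C@H]1[C@H](O)C2(C)OCCO2 | intermediate
16 | cis-fused γ-lactone (C9 carbonyl) | C=C(C)[C@@H]1CC=C(C)[C@@H]2[C@H]1[C@@H](C3(C)OCCO3)OC2=O | intermediate
17 | C17 B-alkyl-9-BBN of 16 | B5(C[C@H](C)[C@@H]1CC=C(C)[C@@H]2[C@H]1[C@@H](C3(C)OCCO3)OC2=O)C6CCCC5CCC6 | intermediate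
18 | (15R) C17 primary alcohol lactone | OC[C@H](C)[C@@H]1CC=C(C)[C@@H]2[C@H]1[C@@H](C3(C)OCCO3)OC2=O | intermediate
19 | C17 TBS ether lactone | CC(C)(C)[Si](C)(C)OC[C@H](C)[C@@H]1CC=C(C)[C@@H]2[C@H]1[C@@H](C3(C)OCCO3)OC2=O | intermediate
20 | C9 diisobutylaluminium hemiacetal | CC(C)(C)[Si](C)(C)OC[C@H](C)[C@@H]1CC=C(C)[C@@H]2[C@H]1[C@@H](C3(C)OCCO3)OC2O[Al](CC(C)C)CC(C)C | intermediate
21 | C9 lactol acetate (anomers) | CC(C)(C)[Si](C)(C)OC[C@H](C)[C@@H]1CC=C(C)[C@@H]2[C@H]1[C@@H](C3(C)OCCO3)OC2OC(C)=O | intermediate
22 | (2-bromoallyl)trimethylsilane | C=C(Br)C[Si](C)(C)C | starting material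
23 | 2,9-cis tetrahydrofuran with 2-bromoallyl on C9 | CC(C)(C)[Si](C)(C)OC[C@H](C)[C@@H]1CC=C(C)[C@@H]2[C@H]1[C@@H](C3(C)OCCO3)O[C@H]2CC(Br)=C | intermediate
24 | 11,12-cis-diol | CC(C)(C)[Si](C)(C)OC[C@H](C)[C@@H]1C[C@H](O)[C@](C)(O)[C@@H]2[C@H]1[C@@H](C3(C)OCCO3)O[C@H]2CC(Br)=C | intermediate
25 | octanoyl chloride | CCCCCCCC(Cl)=O | starting material
26 | C12 octanoate | CC(C)(C)[Si](C)(C)OC[C@H](C)[C@@H]1C[C@H](OC(=O)CCCCCCC)[C@](C)(O)[C@@H]2[C@H]1[C@@H](C3(C)OCCO3)O[C@H]2CC(Br)=C | intermediate
27 | keto diol (C3 methyl ketone, C17–OH, C11–OH) | OC[C@H](C)[C@@H]1C[C@H](OC(=O)CCCCCCC)[C@](C)(O)[C@@H]2[C@H]1[C@@H](C(C)=O)O[C@H]2CC(Br)=C | intermediate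
28 | allyltrimethylsilane | C=CC[Si](C)(C)C | starting material
29 | (3S) tertiary homoallylic alcohol | OC[C@H](C)[C@@H]1C[C@H](OC(=O)CCCCCCC)[C@](C)(O)[C@@H]2[C@H]1[C@@H]([C@@](C)(O)CC=C)O[C@H]2CC(Br)=C | intermediate
30 | C17 triflate of 29 | FC(F)(F)S(=O)(=O)OC[C@H](C)[C@@H]1C[C@H](OC(=O)CCCCCCC)[C@](C)(O)[C@@H]2[C@H]1[C@@H]([C@@](C)(O)CC=C)O[C@H]2CC(Br)=C | intermediate
31 | tricyclic bromo diene (oxepane, tetrahydrofuran, cyclohexane; C3 allyl, C9 2-bromoallyl, C12 octanoate) | C=CC[C@]2(C)OC[C@H](C)[C@@H]3C[C@H](OC(=O)CCCCCCC)[C@](C)(O)[C@@H]4[C@H]3[C@@H]2O[C@H]4CC(Br)=C | intermediate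
32 | C6 B-alkyl-9-BBN of 31 | C(CC[C@]2(C)OC[C@H](C)[C@@H]3C[C@H](OC(=O)CCCCCCC)[C@](C)(O)[C@@H]4[C@H]3[C@@H]2O[C@H]4CC(Br)=C)B5C6CCCC5CCC6 | intermediate
33 | CNP0286133.1 | C=C1CCC[C@]2(C)OC[C@H](C)[C@@H]3C[C@H](OC(=O)CCCCCCC)[C@](C)(O)[C@@H]4[C@H]3[C@@H]2O[C@H]4C1 | target

## Step count and risks

Total steps: 20. Longest linear sequence: 19 (steps 2, 3, then 4–20, from ethyl pyruvate); 18 from (R)-carvone.

**Step 20 (most at risk).** Closure of the nine-membered ring may be too slow, so that oligomerisation, protodeboronation or reduction of the vinylpalladium intermediate takes over. The fallback closes the same ring by a Nozaki–Hiyama–Kishi reaction and then removes the extra oxygen. It sets out from 31. Hydroboration of the allyl group with 9-BBN and perborate oxidation gives the C6 primary alcohol F1, and Dess–Martin oxidation gives the aldehyde F2. CrCl2 with catalytic NiCl2 in DMSO–THF at high dilution adds the C7 vinyl bromide to the C6 aldehyde and gives the cyclic allylic alcohol F3 (C6 epimers). Methyl chloroformate and pyridine give the carbonate F4. Palladium-catalysed formate reduction (Pd(OAc)2, PBu3, HCO2NH4) delivers hydride to the more substituted C6 terminus of the π-allyl and keeps the exocyclic methylene, which comes back to the route at 33.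

**Step 11.** Rotamer mobility of the isopropenyl group may lead to poor facial selectivity at C15. The fallback replaces substrate control by catalyst control. It sets out from 16. Copper hydride-catalysed hydroboration with pinacolborane and a chiral bisphosphine (Cu(OAc)2, DTBM-SEGPHOS, the enantiomer matched to 15R), a method known for unactivated 1,1-disubstituted alkenes, gives the C17 pinacol boronate F5. Perborate oxidation comes back to the route at 18.

**Step 18.** TiCl4 may titanate or ionise the free hydroxyls (above all the tertiary C11–OH), which would degrade the substrate or disturb the chelate and so the facial control at C3. The fallback masks the hydroxyls first. It sets out from 27. TESOTf and 2,6-lutidine at −78 °C give the bis(triethylsilyl) ether F6. The same chelate-controlled Hosomi–Sakurai allylation (SnCl4 or TiCl4, allyltrimethylsilane, −78 °C) on this hydroxyl-free ketone gives the bis-silylated homoallylic alcohol F7. HF·pyridine removes both silyl groups and comes back to the route at 29.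

## Further compounds

F1 | step 20 | C6 primary alcohol from 31 | OCCC[C@]2(C)OC[C@H](C)[C@@H]3C[C@H](OC(=O)CCCCCCC)[C@](C)(O)[C@@H]4[C@H]3[C@@H]2O[C@H]4CC(Br)=C
F2 | step 20 | C6 aldehyde | O=CCC[C@]2(C)OC[C@H](C)[C@@H]3C[C@H](OC(=O)CCCCCCC)[C@](C)(O)[C@@H]4[C@H]3[C@@H]2O[C@H]4CC(Br)=C
F3 | step 20 | cyclised C6 allylic alcohol (C6 epimers) | C=C1C(O)CC[C@]2(C)OC[C@H](C)[C@@H]3C[C@H](OC(=O)CCCCCCC)[C@](C)(O)[C@@H]4[C@H]3[C@@H]2O[C@H]4C1
F4 | step 20 | C6 methyl carbonate | C=C1C(OC(=O)OC)CC[C@]2(C)OC[C@H](C)[C@@H]3C[C@H](OC(=O)CCCCCCC)[C@](C)(O)[C@@H]4[C@H]3[C@@H]2O[C@H]4C1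
F5 | step 11 | C17 pinacol boronate lactone | CC1(C)OB(C[C@H](C)[C@@H]2CC=C(C)[C@@H]3[C@H]2[C@@H](C4(C)OCCO4)OC3=O)OC1(C)C
F6 | step 18 | C11,C17 bis(triethylsilyl) ether of ketone 27 | CC[Si](CC)(CC)OC[C@H](C)[C@@H]1C[C@H](OC(=O)CCCCCCC)[C@](C)(O[Si](CC)(CC)CC)[C@@H]2[C@H]1[C@@H](C(C)=O)O[C@H]2CC(Br)=C
F7 | step 18 | C11,C17 bis(triethylsilyl) ether of 29 | CC[Si](CC)(CC)OC[C@H](C)[C@@H]1C[C@H](OC(=O)CCCCCCC)[C@](C)(O[Si](CC)(CC)CC)[C@@H]2[C@H]1[C@@H]([C@@](C)(O)CC=C)O[C@H]2CC(Br)=C
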